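The 11-hydroxyfarnesyl ether chain is cut at C5'–C6' (locants from the ether CH2), the sp3–sp2 bond inside its 1,5-diene C2'=C3'–C4'–C5'–C6'=C7'; the benzene and lactone rings play no part. Because C5' ends an ethylene bridge on the C2'=C3' alkene, it can be unmasked from a conjugated (E)-dienol: one-pot 9-BBN hydroboration and B-alkyl Suzuki–Miyaura coupling with an (E)-alkenyl iodide (C6'–C12', tertiary alcohol included) forms this bond with both alkene geometries already fixed. The diol is then attached to the para-hydroxyl of methyl 3-O-methylgallate, and the lactone ring of the 2-benzofuran-1(3H)-one is closed last by ortho-formylation, reduction and lactonisation.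

Key step: step 4

Remark: compounds 1, 5 and 9 are taken as purchasable; C11' carries the tertiary hydroxyl.

Step 1
Reactants: 1 methyl hex-5-ynoate
Product: 2 2-methylhept-6-yn-2-ol
Conditions: MeMgBr (3.5 equiv), THF/Et2O, 0 °C to rt; aq NH4Cl
Reagents that add atoms: methylmagnesium bromide, C[Mg]Br
Why: Double Grignard addition to the ester should give the tertiary alcohol, the third equivalent only deprotonating the terminal alkyne, which is restored on work-up.

Step 2
Reactants: 2 2-methylhept-6-yn-2-ol
Product: 4 (6E)-7-iodo-2,6-dimethylhept-6-en-2-ol, via alkenyldimethylalane 3 (not isolated)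
Conditions: Me3Al (3.5 equiv), Cp2ZrCl2 (0.25 equiv), CH2Cl2, 0 °C to rt; then I2, THF, −30 to 0 °C; aq Na2S2O3/NaHCO3
Reagents that add atoms: trimethylaluminium, C[Al](C)C; iodine, II
Why: Zirconium-catalysed methylalumination (Negishi carboalumination) adds methyl and aluminium syn across the terminal alkyne with aluminium on the terminal carbon, and iodinolysis with retention should give the (E)-alkenyl iodide while the tertiary hydroxyl is masked as its aluminium alkoxide.

Step 3
Reactants: 5 (2E)-3-methylpent-2-en-4-yn-1-ol
Product: 6 (2E)-3-methylpenta-2,4-dien-1-ol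
Conditions: H2 (1 atm), Pd/CaCO3 poisoned with Pb(OAc)2 (Lindlar catalyst), quinoline, EtOAc/hexane, 0 °C to rt, stopped after one equivalent of H2
Reagents that add atoms: none
Why: Lindlar semihydrogenation should reduce the terminal alkyne to a vinyl group and leave the trisubstituted (E)-alkene untouched.

Step 4
Reactants: 6 (2E)-3-methylpenta-2,4-dien-1-ol; 4 (6E)-7-iodo-2,6-dimethylhept-6-en-2-ol
Product: 8 (2E,6E)-3,7,11-trimethyldodeca-2,6-diene-1,11-diol, via bis(9-BBN) adduct 7 (not isolated)
Conditions: 9-BBN (2.2 equiv), THF, 0 °C to rt; then 4, Pd(dppf)Cl2 (5 mol %), AsPh3 (10 mol %), aq K3PO4 (3 equiv), DMF/THF, rt; aq NH4Cl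
Reagents that add atoms: none
Why: The hydroxyl of 6 consumes one equivalent of 9-BBN as a borinate, and the second equivalent adds syn and anti-Markovnikov to the terminal C4'=C5' vinyl group of the diene, placing boron on C5' because 9-BBN discriminates strongly between a monosubstituted alkene and the trisubstituted C2'=C3' bond. After activation of boron by the aqueous base, oxidative addition of zerovalent palladium into the C–I bond of 4, transmetalation of the primary alkyl group and reductive elimination form the C5'–C6' bond; this is a B-alkyl Suzuki–Miyaura coupling, the closest known case being the coupling of 9-BBN adducts of terminal alkenes with (E)-alkenyl iodides. No ring is closed and no stereocentre is created. The step needs regioselective monohydroboration and retention of both alkene geometries: the first is secured by the steric demand of 9-BBN, the second by stereoretentive oxidative addition and reductive elimination at sp2 carbon and by the fact that C2'=C3' is never involved. Competing β-hydride elimination of the alkylpalladium intermediate should be suppressed by the wide-bite-angle dppf ligand, and both free hydroxyl groups should be tolerated under the aqueous basic conditions.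

Step 5
Reactants: 8 (2E,6E)-3,7,11-trimethyldodeca-2,6-diene-1,11-diol; 9 methyl 3,4-dihydroxy-5-methoxybenzoate
Product: 10 methyl 3-hydroxy-4-{[(2E,6E)-11-hydroxy-3,7,11-trimethyldodeca-2,6-dien-1-yl]oxy}-5-methoxybenzoate
Conditions: PPh3, DIAD, THF, 0 °C to rt (9 in slight excess)
Reagents that add atoms: none
Why: Mitsunobu etherification should take place at the primary allylic hydroxyl of 8 (the tertiary one is inert) and at the more acidic 4-hydroxyl of 9, para to the ester, by SN2 displacement without allylic transposition.

Step 6
Reactants: 10 methyl 3-hydroxy-4-{[(2E,6E)-11-hydroxy-3,7,11-trimethyldodeca-2,6-dien-1-yl]oxy}-5-methoxybenzoate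
Product: 11 methyl 2-formyl-3-hydroxy-4-{[(2E,6E)-11-hydroxy-3,7,11-trimethyldodeca-2,6-dien-1-yl]oxy}-5-methoxybenzoate
Conditions: MgCl2 (anhydrous), Et3N, paraformaldehyde, THF, reflux; aq citric acid
Reagents that add atoms: paraformaldehyde (formaldehyde units), C=O
Why: Magnesium-mediated ortho-formylation (Casnati–Skattebøl) delivers formaldehyde within the magnesium phenoxide to the only free ortho position, C2, which is also para to the methoxy group, and a second formaldehyde oxidises the benzylic alkoxide to the aldehyde under basic conditions that spare the alkenes and the allylic ether; any alkoxide that lactonises first would already be 13 and would pass through step 7 unchanged.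

Step 7
Reactants: 11 methyl 2-formyl-3-hydroxy-4-{[(2E,6E)-11-hydroxy-3,7,11-trimethyldodeca-2,6-dien-1-yl]oxy}-5-methoxybenzoate
Product: 13 farnesylemefuranone E, via hydroxymethyl benzoate 12 (not isolated)
Conditions: NaBH4, MeOH/THF, 0 °C; then AcOH, rt
Reagents that add atoms: none
Why: Borohydride reduction of the aldehyde gives the ortho-hydroxymethyl benzoate, whose 5-exo-trig lactonisation onto the neighbouring methyl ester should close the 2-benzofuranone ring.

Compound list
1 | methyl hex-5-ynoate | C#CCCCC(=O)OC | starting material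
2 | 2-methylhept-6-yn-2-ol | C#CCCCC(C)(C)O | intermediate
3 | [(1E)-6-(dimethylalumanyloxy)-2,6-dimethylhept-1-en-1-yl]dimethylalumane | C[Al](C)/C=C(\C)CCCC(C)(C)O[Al](C)C | intermediate
4 | (6E)-7-iodo-2,6-dimethylhept-6-en-2-ol | I/C=C(\C)CCCC(C)(C)O | intermediate
5 | (2E)-3-methylpent-2-en-4-yn-1-ol | OC/C=C(\C)C#C | starting material
6 | (2E)-3-methylpenta-2,4-dien-1-ol | OC/C=C(\C)C=C | intermediate
7 | 9-{[(2E)-5-(9-borabicyclo[3.3.1]nonan-9-yl)-3-methylpent-2-en-1-yl]oxy}-9-borabicyclo[3.3.1]nonane | B1(OC/C=C(\C)CCB4C5CCCC4CCC5)C2CCCC1CCC2 | intermediate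
8 | (2E,6E)-3,7,11-trimethyldodeca-2,6-diene-1,11-diol | OC/C=C(\C)CC/C=C(\C)CCCC(C)(C)O | intermediate
9 | methyl 3,4-dihydroxy-5-methoxybenzoate (methyl 3-O-methylgallate) | COC(=O)c1cc(O)c(O)c(OC)c1 | starting material
10 | methyl 3-hydroxy-4-{[(2E,6E)-11-hydroxy-3,7,11-trimethyldodeca-2,6-dien-1-yl]oxy}-5-methoxybenzoate | COC(=O)c1cc(O)c(OC/C=C(\C)CC/C=C(\C)CCCC(C)(C)O)c(OC)c1 | intermediate
11 | methyl 2-formyl-3-hydroxy-4-{[(2E,6E)-11-hydroxy-3,7,11-trimethyldodeca-2,6-dien-1-yl]oxy}-5-methoxybenzoate | COC(=O)c1cc(OC)c(OC/C=C(\C)CC/C=C(\C)CCCC(C)(C)O)c(O)c1C=O | intermediate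
12 | methyl 3-hydroxy-2-(hydroxymethyl)-4-{[(2E,6E)-11-hydroxy-3,7,11-trimethyldodeca-2,6-dien-1-yl]oxy}-5-methoxybenzoate | COC(=O)c1cc(OC)c(OC/C=C(\C)CC/C=C(\C)CCCC(C)(C)O)c(O)c1CO | intermediate
13 | farnesylemefuranone E, 4-hydroxy-5-{[(2E,6E)-11-hydroxy-3,7,11-trimethyldodeca-2,6-dien-1-yl]oxy}-6-methoxy-2-benzofuran-1(3H)-one | COc1cc2c(c(O)c1OC/C=C(\C)CC/C=C(\C)CCCC(C)(C)O)COC2=O | target

Total step count: 7. Longest linear sequence: 6 steps (1 → 2 → 4 → 8 → 10 → 11 → 13).

Steps most likely to fail

Step 4. The hydroboration of the conjugated diene may be incomplete or unselective (addition at the internal position or twofold hydroboration), and the homoallylic borane may undergo protodeboronation or β-hydride elimination during transmetalation. The fallback sets out from 4 and returns at 8; it forms the same C5'–C6' bond by a Negishi coupling. Commercial (4-iodobut-1-yn-1-yl)trimethylsilane would be converted with Zn dust and LiCl in THF into [4-(trimethylsilyl)but-3-yn-1-yl]zinc iodide F1, used in excess so that the first equivalent only deprotonates the tertiary alcohol. Pd(dppf)Cl2-catalysed coupling with 4 should give (6E)-2,6-dimethyl-11-(trimethylsilyl)undec-6-en-10-yn-2-ol F2. K2CO3 in MeOH would remove the silyl group to give (6E)-2,6-dimethylundec-6-en-10-yn-2-ol F3. A second Cp2ZrCl2-catalysed methylalumination with Me3Al would give [(1E,5E)-10-(dimethylalumanyloxy)-2,6,10-trimethylundeca-1,5-dien-1-yl]dimethylalumane F4, which after activation with n-BuLi would be trapped with paraformaldehyde to give 8.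

Step 5. Etherification may occur at the 3-hydroxyl or at both hydroxyls of the catechol, or the catechol may be diverted into a cyclic phosphorane by the phosphine/azodicarboxylate pair. The fallback sets out from 8 and returns at 10. CBr4/PPh3 in CH2Cl2 at −20 °C should convert only the primary allylic hydroxyl into (6E,10E)-12-bromo-2,6,10-trimethyldodeca-6,10-dien-2-ol F5. This bromide would alkylate 9 with one equivalent of KHCO3 in DMF at rt, where only the more acidic 4-hydroxyl is ionised, so that 10 should form by SN2 alkylation.

Step 6. Electrophilic attack at the crowded position between the ester and the phenol may be slow, and prolonged heating with the magnesium salt may ionise the allylic aryl ether. The fallback sets out from 10 and returns at 12, and so at 13, bypassing aldehyde 11; it replaces formylation–reduction by a boron-templated ortho-hydroxymethylation. PhB(OH)2, paraformaldehyde and catalytic propionic acid in toluene at reflux with removal of water should give methyl 8-{[(2E,6E)-11-hydroxy-3,7,11-trimethyldodeca-2,6-dien-1-yl]oxy}-7-methoxy-2-phenyl-4H-1,3,2-benzodioxaborinine-5-carboxylate F6. Exchange with propane-1,3-diol would free 12, which lactonises to 13 as in step 7.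

Further compounds
F1 | step 4 | [4-(trimethylsilyl)but-3-yn-1-yl]zinc iodide | C[Si](C)(C)C#CCC[Zn]I
F2 | step 4 | (6E)-2,6-dimethyl-11-(trimethylsilyl)undec-6-en-10-yn-2-ol | C[Si](C)(C)C#CCC/C=C(\C)CCCC(C)(C)O
F3 | step 4 | (6E)-2,6-dimethylundec-6-en-10-yn-2-ol | C#CCC/C=C(\C)CCCC(C)(C)O
F4 | step 4 | [(1E,5E)-10-(dimethylalumanyloxy)-2,6,10-trimethylundeca-1,5-dien-1-yl]dimethylalumane | C[Al](C)/C=C(\C)CC/C=C(\C)CCCC(C)(C)O[Al](C)C
F5 | step 5 | (6E,10E)-12-bromo-2,6,10-trimethyldodeca-6,10-dien-2-ol | BrC/C=C(\C)CC/C=C(\C)CCCC(C)(C)O
F6 | step 6 | methyl 8-{[(2E,6E)-11-hydroxy-3,7,11-trimethyldodeca-2,6-dien-1-yl]oxy}-7-methoxy-2-phenyl-4H-1,3,2-benzodioxaborinine-5-carboxylate | COC(=O)c1cc(OC)c(OC/C=C(\C)CC/C=C(\C)CCCC(C)(C)O)c2OB(c3ccccc3)OCc12
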